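## Structural features

The target is a cis-fused hydroazulene. Ring A is a cyclopentane (C1–C5) and ring B a cycloheptene (C1, C5–C10), sharing the C1–C5 bond. C1 is the methyl-bearing fusion carbon, C2 and C3 are CH2, C4 carries hydroxyl and isopropyl, C5 is the fusion CH, C6 carries the 4-methoxybenzoate, C7 is CH2, C8=C9 is the methyl-substituted alkene and C10 carries the acetate.

The five stereocentres C10, C1, C5, C6 and C4 form one unbroken chain around the quaternary C1 and the tertiary C5 (1S,4R,5R,6S,10S in these locants). The angular methyl, H5, the C4 hydroxyl and the C10 acetoxy group lie on one face; the isopropyl group and the C6 ester lie on the other, so the two acyloxy groups are trans across ring B.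

Fragile points are the allylic acetate at C10 (ionisation, elimination) and the tertiary C4 alcohol, which becomes a retro-aldol or elimination partner whenever C6 is a carbonyl group. The C5–H next to such a carbonyl group can epimerise to the trans series, and two different esters sit on two secondary oxygens.

The real difficulty is the stereochemistry around ring B and not the ring itself. The C10 oxygen must end on the convex face, the face from which a hydride would be expected to approach a ring ketone, and the two secondary oxygens must be told apart.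

The key step exploits the fact that C6 and C10 are both bonded, on the same face, to the adjacent ring A carbons C5 and C1 and both carry oxygen. Joined to each other they form a cyclobutene fused cis to a cyclopentanone, the photoadduct of a 3-methylcyclopentenone and acetylene. Cleavage of the C6=C10 bond returns both carbons at the aldehyde level.

## Logic of the disconnections

24 to 22 and 23: the C6–O acyl bond is cut last. In 22 the only acylable hydroxyl is the secondary one at C6, so no protecting group is needed and the bulky aroyl group is absent during ring closure. The forward step only has to distinguish a secondary from a tertiary alcohol.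

22 to 20 (through 21): the O–Si bond and then C8=C9 are cut. The alkene is the only ring B bond without a stereocentre, and metathesis places the trisubstituted alkene exactly between C7 and C10. The target becomes a cyclopentane with two cis side arms. The forward step must close a seven-membered trisubstituted alkene beside the quaternary C1.

20 to 18 (through 19): the acetyl C–O bond and the C6–H and C10–H bonds are cut, turning both carbinol centres into ketones. A hydride added to a ring B ketone at C10 would be expected from the convex face and would give the wrong epimer. In the open-chain diketone both centres can be set by one enantiomer of an oxazaborolidine catalyst, because in each ketone the ring A side is the larger substituent. The forward steps need catalyst control at two hindered ketones and acetylation of the C10 hydroxyl in the presence of the more screened C6 hydroxyl.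

18 to 12 (through 17 and 15): C9–C10 and C6–C7 are cut. 13 supplies C9 and a terminal CH2 that is lost later; 16 supplies C7, C8 and the C8 methyl. The configuration of the two carbinols formed is immaterial because both are oxidised. The whole C7–C9 insert comes from two commercial Grignard reagents. The first reagent must take the C10 formyl group, after which the alkoxide masks the C6 formyl group as a lactol. An enolate-based closure onto a free C6 aldehyde was not adopted, because that aldehyde is epimerisable at C5 and is tied up as a lactol as soon as C10 carries an alkoxide.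

12 to 10: the two formyl carbons are rejoined as the C6=C10 alkene (ozonolysis transform). This stores both carbonyl groups and their cis relationship in one strained alkene and keeps the epimerisable dialdehyde out of all earlier steps. No other alkene may be present at the ozonolysis stage.

10 to 7 (through 9 and 8): the silyl ether is cut, then the C3–H bond and one C–O bond, which traces the tertiary alcohol to the convex-face epoxide of the C3=C4 alkene. Direct addition of an isopropyl nucleophile to the ketone would put isopropyl on the convex face and give the wrong C4 epimer. Oxygen delivered to the alkene from the convex face, followed by hydride at C3, gives the right one. The peracid must choose the trisubstituted alkene over the cyclobutene and the convex over the concave face.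

7 to 3 (through 5, with 6): the C4–isopropyl bond is cut at the sp2 stage; the alkene comes from the enol triflate of the ketone. Enolisation must go toward C3 and not toward the ring-fusion carbon, and the coupling must tolerate a secondary alkyl nucleophile.

3 to 1 and 2: the cyclobutene is cut at C1–C10 and C5–C6. Both partners are commercial and achiral; two skeletal bonds, one ring and the C1 and C5 stereocentres come from one step. The forward step needs enantiofacial control by a chiral Lewis acid; cis fusion is automatic.

## Other disconnections considered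

Alternative 1: The cut is C5–C6. In the forward direction a C6 dithiane anion, tethered through C7–C10 to C1, would open a C4–C5 epoxide at C5 (7-exo, anti to the oxygen) to give A1.
- In its favour: one polar step closes ring B, sets C5 by inversion and releases the C4 carbinol with a relative configuration that follows from the mechanism. A1 already holds the C8 methyl, the C8=C9 alkene and a protected C10 oxygen. Only dithiane removal, C6 reduction and two acylations would remain, a shorter endgame than in the chosen plan, which is a point in which it is the better.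
- Against it: the attacked carbon lies between two fully substituted carbons, and a bulky, basic anion may instead convert the epoxide into an allylic alcohol or be quenched by the allylic C7 protons. The substrate needs the quaternary C1, the C10 stereocentre, a Z-trisubstituted alkene and a stereodefined epoxide, all made without a ring template. Unmasking gives a ketone with the alkene one carbon away and an epimerisable C5.
- Comparison: on mechanism the ionic opening is as predictable as, or more predictable than, the untested enantioselective photoreaction. On structure the chosen plan creates C1 and C5 together from achiral material. On step economy the short endgame of the alternative is outweighed by a longer substrate synthesis.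

Alternative 2: The cut is C1–C5, traced back to a C1–C6 bond of a decalin. In the forward direction base would trigger a 1,2-shift in the monomesylate of a C5,C6 cis-diol; C1 migrates anti to the leaving group and C6 becomes a ketone, giving A2.
- In its favour: the shift is stereospecific and of a long-established type, and decalin precursors are available in either enantiomeric series by robust annulation chemistry. In certainty of absolute configuration it is the better of the two plans; in delivering the cis fusion and the quaternary C1 in one stereospecific event it is the equal.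
- Against it: A2 has no C8 methyl and no C8=C9 alkene, and C10 is at the ketone level. The methyl group would have to be introduced at a ring position remote from both carbonyl groups, and the C10 ketone would later need reduction on the ring from the unfavourable concave face. The migration terminus sits next to the C4 silyl ether, so fragmentation or elimination could compete, and the basic conditions expose the new C5–H to epimerisation.
- Comparison: the chosen plan brings C8, its methyl and the alkene in with the building blocks and sets C4 before ring B exists. The alternative needs a four-stereocentre decalin first and several late adjustments, so it is longer.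

Alternative 3: The cuts are C2–C3 and C4–C5 of ring A. In the forward direction catalytic SmI2 would form the C6 ketyl of a ring B ketone fused to a cyclopropane and open the C2–C5 bond. The C2 radical would add to an isopropyl-substituted terminal alkyne and the vinyl radical would close on C5, giving A3.
- In its favour: it is catalytic and redox-neutral, forms two C–C bonds and one ring like the chosen key step (an equal on that count) and installs the isopropyl group directly, which is better than the two steps used here.
- Against it: the ketyl would have to break the bond that gives a primary radical and not the C1–C5 bond that gives a tertiary one. The substrate already contains the C1, C8 and C10 stereocentres and needs its own asymmetric synthesis. A3 lacks the C4 hydroxyl and the C8=C9 alkene: hydration of C3=C4 would be needed late, in the presence of the ketone, and dehydrogenation at C8–C9 has no activating group, while the C8 stereocentre it carries is superfluous.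
- Comparison: mechanistically elegant but less secure for fused alkyl cyclopropyl ketones, and it would need more redox steps after the key step than the chosen plan.

Key step: step 1

Assumption: the oxazaborolidine from (S)-α,α-diphenylprolinol is taken to cover the Re face at the methyl-bearing carbon of the bound enone; if the sense is the opposite, the enantiomeric catalyst is used. Skeleton locants C1–C10 as defined above are used for all intermediates.

## Route

Step 1
Reactants: 1 3-methylcyclopent-2-en-1-one; 2 acetylene
Product: 3 (1S,5R)-5-methylbicyclo[3.2.0]hept-6-en-2-one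
Conditions: B-(2,4,6-trifluorophenyl)oxazaborolidine from (S)-α,α-diphenylprolinol activated with AlBr3 (0.5 equiv), CH2Cl2 saturated with 2, hν (366 nm), −75 °C, stopped before full conversion
Reagents that add atoms: none
Why: Proposed new method: the Lewis acid binds the carbonyl oxygen and shifts the enone absorption to longer wavelength, so that at 366 nm mainly the chiral complex is excited; its triplet adds 2 to give a 1,4-diradical that collapses to the cyclobutene after spin inversion. The closest known reactions are the racemic enone–acetylene photocycloaddition and the enantioselective enone–alkene photocycloaddition catalysed by AlBr3-activated oxazaborolidines; only the pairing of the chiral Lewis acid with an alkyne is new. The four-membered ring is closed by intermolecular (2+2) cycloaddition, the second bond forming by radical recombination; a trans-fused four-five system is too strained, so C1 and C5 are cis. Their absolute configuration is set by the catalyst, whose aryl group covers one face of the bound enone, and 2 must add to the face that is Si at the methyl-bearing carbon. Only enantiofacial selectivity is needed, because 2 is symmetric and carries no substituent to orient. The uncatalysed racemic reaction should be held down by the weak absorption of free 1 at 366 nm and by the low temperature. The product is a β,γ-unsaturated ketone that could undergo a photochemical 1,3-acyl shift, hence the long wavelength and the incomplete conversion.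

Step 2
Reactants: 3 (1S,5R)-5-methylbicyclo[3.2.0]hept-6-en-2-one
Product: 5 (1S,5R)-5-methylbicyclo[3.2.0]hepta-2,6-dien-2-yl trifluoromethanesulfonate, via potassium enolate 4 (not isolated)
Conditions: KN(SiMe3)2, THF, −78 °C; then PhNTf2, −78 → 0 °C
Reagents that add atoms: N-phenylbis(trifluoromethanesulfonimide), O=S(=O)(N(c1ccccc1)S(=O)(=O)C(F)(F)F)C(F)(F)F
Why: Kinetic enolisation with a bulky amide base takes the accessible C3 methylene, since the other enolate would place a double bond at the fusion carbon of the strained bicycle; O-sulfonylation then gives the enol triflate and no stereocentre is touched.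

Step 3
Reactants: 5 (1S,5R)-5-methylbicyclo[3.2.0]hepta-2,6-dien-2-yl trifluoromethanesulfonate; 6 isopropylmagnesium chloride
Product: 7 (1S,5R)-5-methyl-2-(propan-2-yl)bicyclo[3.2.0]hepta-2,6-diene
Conditions: Fe(acac)3 (5 mol%), THF/NMP, −30 °C; volatile product carried on in solution
Reagents that add atoms: none
Why: Iron-catalysed Kumada-type coupling of an alkenyl triflate with an alkyl Grignard reagent is fast at low temperature and is not prone to isomerisation of the secondary alkyl group; the cyclobutene is inert.

Step 4
Reactants: 7 (1S,5R)-5-methyl-2-(propan-2-yl)bicyclo[3.2.0]hepta-2,6-diene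
Product: 8 (1S,2R,4S,6R)-6-methyl-2-(propan-2-yl)-3-oxatricyclo[4.2.0.0(2,4)]oct-7-ene
Conditions: mCPBA (1.0 equiv), NaHCO3, CH2Cl2, −20 → 0 °C
Reagents that add atoms: 3-chloroperoxybenzoic acid, OOC(=O)c1cccc(Cl)c1
Why: Prilezhaev epoxidation; the electron-rich trisubstituted alkene should react well before the disubstituted cyclobutene, and the peracid approaches the cup-shaped bicycle from its convex face, away from the four-membered ring, which sets C3 and C4 with oxygen on the face of the angular methyl group. The buffer protects the acid-labile epoxide.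

Step 5
Reactants: 8 (1S,2R,4S,6R)-6-methyl-2-(propan-2-yl)-3-oxatricyclo[4.2.0.0(2,4)]oct-7-ene
Product: 9 (1S,2R,5R)-5-methyl-2-(propan-2-yl)bicyclo[3.2.0]hept-6-en-2-ol
Conditions: LiEt3BH, THF, 0 °C → rt
Reagents that add atoms: none
Why: SN2 opening of the epoxide by hydride at the less substituted C3, the ring carbon farthest from the four-membered ring; the C4–O bond is not broken, so the tertiary alcohol keeps the configuration set in step 4.

Step 6
Reactants: 9 (1S,2R,5R)-5-methyl-2-(propan-2-yl)bicyclo[3.2.0]hept-6-en-2-ol
Product: 10 triethyl{[(1S,2R,5R)-5-methyl-2-(propan-2-yl)bicyclo[3.2.0]hept-6-en-2-yl]oxy}silane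
Conditions: Et3SiOTf, 2,6-lutidine, CH2Cl2, −78 → 0 °C
Reagents that add atoms: triethylsilyl trifluoromethanesulfonate, CC[Si](CC)(CC)OS(=O)(=O)C(F)(F)F
Why: Silyl triflates silylate hindered tertiary alcohols; the ether removes the acidic proton and any chelation or retro-aldol pathway once C6 is a carbonyl group, and it adds the bulk beside C6 on which the later site selections rely.

Step 7
Reactants: 10 triethyl{[(1S,2R,5R)-5-methyl-2-(propan-2-yl)bicyclo[3.2.0]hept-6-en-2-yl]oxy}silane
Product: 12 (1S,2S,3R)-1-methyl-3-(propan-2-yl)-3-[(triethylsilyl)oxy]cyclopentane-1,2-dicarbaldehyde, via secondary ozonide 11 (not isolated)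
Conditions: O3, CH2Cl2, −78 °C; then PPh3, −78 °C → rt; used crude
Reagents that add atoms: ozone, [O-][O+]=O
Why: Ozonolysis (Criegee mechanism) of the only alkene; reduction of the ozonide with the phosphine is neutral, so C5, now next to a formyl group, should not epimerise, and C6 and C10 are released as aldehydes cis on C5 and C1.

Step 8
Reactants: 12 (1S,2S,3R)-1-methyl-3-(propan-2-yl)-3-[(triethylsilyl)oxy]cyclopentane-1,2-dicarbaldehyde; 13 vinylmagnesium bromide
Product: 15 (3aS,6R,6aS)-3-ethenyl-3a-methyl-6-(propan-2-yl)-6-[(triethylsilyl)oxy]hexahydro-1H-cyclopenta[c]furan-1-ol (epimers at the two furan CH carbons), via open hydroxy aldehyde 14 (not isolated)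
Conditions: 13 (1.05 equiv), THF, −78 °C, slow addition; NH4Cl
Reagents that add atoms: none
Why: Grignard 1,2-addition; the C6 formyl group sits on a carbon flanked by two fully substituted carbons, one bearing OSiEt3, so the reagent should take the C10 formyl group on the methyl-bearing carbon. The alkoxide then closes onto the cis C6 formyl group, and the lactolate shields it from a second addition and from enolisation; the C10 configuration need not be controlled.

Step 9
Reactants: 15 (3aS,6R,6aS)-3-ethenyl-3a-methyl-6-(propan-2-yl)-6-[(triethylsilyl)oxy]hexahydro-1H-cyclopenta[c]furan-1-ol; 16 2-methylallylmagnesium chloride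
Product: 17 1-[(1S,2R,3R)-2-(1-hydroxy-3-methylbut-3-en-1-yl)-1-methyl-3-(propan-2-yl)-3-[(triethylsilyl)oxy]cyclopentyl]prop-2-en-1-ol (epimers at both carbinol carbons)
Conditions: 16 (2.5 equiv), THF, −78 → 0 °C
Reagents that add atoms: none
Why: The magnesium lactolate is in equilibrium with the alkoxy aldehyde, to which an allyl-type Grignard reagent adds faster than it deprotonates; this forms C6–C7, and both carbinol centres are oxidised next so their configuration is irrelevant.

Step 10
Reactants: 17 1-[(1S,2R,3R)-2-(1-hydroxy-3-methylbut-3-en-1-yl)-1-methyl-3-(propan-2-yl)-3-[(triethylsilyl)oxy]cyclopentyl]prop-2-en-1-ol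
Product: 18 1-[(1S,2S,3R)-1-methyl-2-(3-methylbut-3-enoyl)-3-(propan-2-yl)-3-[(triethylsilyl)oxy]cyclopentyl]prop-2-en-1-one
Conditions: 1,1,1-triacetoxy-1,1-dihydro-1,2-benziodoxol-3(1H)-one (Dess–Martin periodinane), NaHCO3, CH2Cl2, 0 °C → rt; used directly
Reagents that add atoms: none
Why: Dess–Martin oxidation of both secondary alcohols under buffered, non-basic conditions, which should keep the C7 methylene ketone out of conjugation and C5 unepimerised; with the silyl ether in place no β-hydroxy ketone is present.

Step 11
Reactants: 18 1-[(1S,2S,3R)-1-methyl-2-(3-methylbut-3-enoyl)-3-(propan-2-yl)-3-[(triethylsilyl)oxy]cyclopentyl]prop-2-en-1-one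
Product: 19 (1S)-1-[(1S,2R,3R)-2-[(1S)-1-hydroxy-3-methylbut-3-en-1-yl]-1-methyl-3-(propan-2-yl)-3-[(triethylsilyl)oxy]cyclopentyl]prop-2-en-1-ol
Conditions: (R)-1-methyl-3,3-diphenyltetrahydro-1H,3H-pyrrolo[1,2-c][1,3,2]oxazaborole ((R)-Me-CBS, 0.5 equiv), catecholborane, toluene, −78 → −20 °C; MeOH, then aq. NaOH wash
Reagents that add atoms: none
Why: Corey–Bakshi–Shibata reduction; in each ketone the ring A carbon (quaternary C1 beside C10, the doubly flanked C5 beside C6) is the large group and vinyl or the methallyl CH2 the small one, so the (R)-catalyst should give the (S)-carbinol at both centres. Catecholborane at low temperature favours 1,2-reduction of the enone and does not hydroborate the alkenes.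

Step 12
Reactants: 19 (1S)-1-[(1S,2R,3R)-2-[(1S)-1-hydroxy-3-methylbut-3-en-1-yl]-1-methyl-3-(propan-2-yl)-3-[(triethylsilyl)oxy]cyclopentyl]prop-2-en-1-ol
Product: 20 (1S)-1-[(1S,2R,3R)-2-[(1S)-1-hydroxy-3-methylbut-3-en-1-yl]-1-methyl-3-(propan-2-yl)-3-[(triethylsilyl)oxy]cyclopentyl]prop-2-en-1-yl acetate
Conditions: Ac2O (1.1 equiv), DMAP (cat.), Et3N, CH2Cl2, −20 → 0 °C
Reagents that add atoms: acetic anhydride, CC(=O)OC(C)=O
Why: DMAP-catalysed acylation is sensitive to crowding: the C10 hydroxyl has a flat vinyl group as one neighbour, whereas the C6 hydroxyl is screened by C5 and the silyloxy-bearing C4, so the first equivalent of anhydride should go to C10.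

Step 13
Reactants: 20 (1S)-1-[(1S,2R,3R)-2-[(1S)-1-hydroxy-3-methylbut-3-en-1-yl]-1-methyl-3-(propan-2-yl)-3-[(triethylsilyl)oxy]cyclopentyl]prop-2-en-1-yl acetate
Product: 21 (3R,3aR,4S,8S,8aS)-4-hydroxy-6,8a-dimethyl-3-(propan-2-yl)-3-[(triethylsilyl)oxy]-1,2,3,3a,4,5,8,8a-octahydroazulen-8-yl acetate
Conditions: second-generation Hoveyda–Grubbs catalyst, RuCl2(H2IMes)(=CH-C6H4-2-OiPr) (5–10 mol%), toluene (5 mM), 80 °C
Reagents that add atoms: none
Why: Ring-closing metathesis; the catalyst loads on the monosubstituted vinyl group and closes onto the 1,1-disubstituted alkene, helped by the cis arrangement of the two arms on ring A; the C8=C9 alkene can only be Z in a seven-membered ring and no stereocentre is formed.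

Step 14
Reactants: 21 (3R,3aR,4S,8S,8aS)-4-hydroxy-6,8a-dimethyl-3-(propan-2-yl)-3-[(triethylsilyl)oxy]-1,2,3,3a,4,5,8,8a-octahydroazulen-8-yl acetate
Product: 22 (3R,3aR,4S,8S,8aS)-3,4-dihydroxy-6,8a-dimethyl-3-(propan-2-yl)-1,2,3,3a,4,5,8,8a-octahydroazulen-8-yl acetate
Conditions: HF·pyridine, THF/pyridine, 0 °C → rt
Reagents that add atoms: none
Why: Fluoride-driven cleavage of the Si–O bond; buffered hydrogen fluoride should leave the allylic acetate and the alkene untouched.

Step 15
Reactants: 22 (3R,3aR,4S,8S,8aS)-3,4-dihydroxy-6,8a-dimethyl-3-(propan-2-yl)-1,2,3,3a,4,5,8,8a-octahydroazulen-8-yl acetate; 23 4-methoxybenzoyl chloride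
Product: 24 (3R,3aR,4S,8S,8aS)-8-(acetyloxy)-3-hydroxy-6,8a-dimethyl-3-(propan-2-yl)-1,2,3,3a,4,5,8,8a-octahydroazulen-4-yl 4-methoxybenzoate (target)
Conditions: 23 (1.5 equiv), DMAP, pyridine, CH2Cl2, rt
Reagents that add atoms: none
Why: DMAP-catalysed acylation esterifies the secondary C6 hydroxyl while the tertiary C4 hydroxyl is inert under these conditions; the C10 acetate cannot migrate to C6 because the two oxygens are trans across ring B.

## Compound list

1 | 3-methylcyclopent-2-en-1-one | CC1=CC(=O)CC1 | starting material
2 | acetylene | C#C | starting material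
3 | (1S,5R)-5-methylbicyclo[3.2.0]hept-6-en-2-one | C1=C[C@@]2(C)CCC(=O)[C@@H]12 | intermediate
4 | potassium (1S,5R)-5-methylbicyclo[3.2.0]hepta-2,6-dien-2-olate | C1=C[C@@]2(C)CC=C([O-])[C@@H]12.[K+] | intermediate (not isolated)
5 | (1S,5R)-5-methylbicyclo[3.2.0]hepta-2,6-dien-2-yl trifluoromethanesulfonate | C1=C[C@@]2(C)CC=C(OS(=O)(=O)C(F)(F)F)[C@@H]12 | intermediate
6 | isopropylmagnesium chloride | CC(C)[Mg]Cl | starting material
7 | (1S,5R)-5-methyl-2-(propan-2-yl)bicyclo[3.2.0]hepta-2,6-diene | C1=C[C@@]2(C)CC=C(C(C)C)[C@@H]12 | intermediate
8 | (1S,2R,4S,6R)-6-methyl-2-(propan-2-yl)-3-oxatricyclo[4.2.0.0(2,4)]oct-7-ene | C1=C[C@@]2(C)C[C@@H]3O[C@]3(C(C)C)[C@@H]12 | intermediate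
9 | (1S,2R,5R)-5-methyl-2-(propan-2-yl)bicyclo[3.2.0]hept-6-en-2-ol | C1=C[C@@]2(C)CC[C@@](O)(C(C)C)[C@@H]12 | intermediate
10 | triethyl{[(1S,2R,5R)-5-methyl-2-(propan-2-yl)bicyclo[3.2.0]hept-6-en-2-yl]oxy}silane | C1=C[C@@]2(C)CC[C@@](O[Si](CC)(CC)CC)(C(C)C)[C@@H]12 | intermediate
11 | secondary ozonide of 10 (1,2,4-trioxolane spanning C6 and C10, both ring-fusion forms) | O1OC2OC1[C@@]3(C)CC[C@@](O[Si](CC)(CC)CC)(C(C)C)[C@@H]23 | intermediate (not isolated)
12 | (1S,2S,3R)-1-methyl-3-(propan-2-yl)-3-[(triethylsilyl)oxy]cyclopentane-1,2-dicarbaldehyde | O=C[C@@]1(C)CC[C@@](O[Si](CC)(CC)CC)(C(C)C)[C@H]1C=O | intermediate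
13 | vinylmagnesium bromide | C=C[Mg]Br | starting material
14 | (1S,2S,5R)-2-(1-hydroxyprop-2-en-1-yl)-2-methyl-5-(propan-2-yl)-5-[(triethylsilyl)oxy]cyclopentane-1-carbaldehyde (both carbinol epimers) | C=CC(O)[C@@]1(C)CC[C@@](O[Si](CC)(CC)CC)(C(C)C)[C@H]1C=O | intermediate (not isolated)
15 | (3aS,6R,6aS)-3-ethenyl-3a-methyl-6-(propan-2-yl)-6-[(triethylsilyl)oxy]hexahydro-1H-cyclopenta[c]furan-1-ol (epimers at C1 and C3 of the furan ring) | C=CC1OC(O)[C@H]2[C@]1(C)CC[C@@]2(O[Si](CC)(CC)CC)C(C)C | intermediate
16 | 2-methylallylmagnesium chloride | C=C(C)C[Mg]Cl | starting material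
17 | 1-[(1S,2R,3R)-2-(1-hydroxy-3-methylbut-3-en-1-yl)-1-methyl-3-(propan-2-yl)-3-[(triethylsilyl)oxy]cyclopentyl]prop-2-en-1-ol (epimers at both carbinol carbons) | C=CC(O)[C@@]1(C)CC[C@@](O[Si](CC)(CC)CC)(C(C)C)[C@H]1C(O)CC(C)=C | intermediate
18 | 1-[(1S,2S,3R)-1-methyl-2-(3-methylbut-3-enoyl)-3-(propan-2-yl)-3-[(triethylsilyl)oxy]cyclopentyl]prop-2-en-1-one | C=CC(=O)[C@@]1(C)CC[C@@](O[Si](CC)(CC)CC)(C(C)C)[C@H]1C(=O)CC(C)=C | intermediate
19 | (1S)-1-[(1S,2R,3R)-2-[(1S)-1-hydroxy-3-methylbut-3-en-1-yl]-1-methyl-3-(propan-2-yl)-3-[(triethylsilyl)oxy]cyclopentyl]prop-2-en-1-ol | C=C[C@H](O)[C@@]1(C)CC[C@@](O[Si](CC)(CC)CC)(C(C)C)[C@H]1[C@@H](O)CC(C)=C | intermediate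
20 | (1S)-1-[(1S,2R,3R)-2-[(1S)-1-hydroxy-3-methylbut-3-en-1-yl]-1-methyl-3-(propan-2-yl)-3-[(triethylsilyl)oxy]cyclopentyl]prop-2-en-1-yl acetate | C=C[C@H](OC(C)=O)[C@@]1(C)CC[C@@](O[Si](CC)(CC)CC)(C(C)C)[C@H]1[C@@H](O)CC(C)=C | intermediate
21 | (3R,3aR,4S,8S,8aS)-4-hydroxy-6,8a-dimethyl-3-(propan-2-yl)-3-[(triethylsilyl)oxy]-1,2,3,3a,4,5,8,8a-octahydroazulen-8-yl acetate | O[C@H]1CC(C)=C[C@H](OC(C)=O)[C@@]2(C)CC[C@@](O[Si](CC)(CC)CC)(C(C)C)[C@@H]12 | intermediate
22 | (3R,3aR,4S,8S,8aS)-3,4-dihydroxy-6,8a-dimethyl-3-(propan-2-yl)-1,2,3,3a,4,5,8,8a-octahydroazulen-8-yl acetate | O[C@H]1CC(C)=C[C@H](OC(C)=O)[C@@]2(C)CC[C@@](O)(C(C)C)[C@@H]12 | intermediate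
23 | 4-methoxybenzoyl chloride | COc1ccc(cc1)C(Cl)=O | starting material
24 | (3R,3aR,4S,8S,8aS)-8-(acetyloxy)-3-hydroxy-6,8a-dimethyl-3-(propan-2-yl)-1,2,3,3a,4,5,8,8a-octahydroazulen-4-yl 4-methoxybenzoate | COc1ccc(C(=O)O[C@H]2CC(C)=C[C@H](OC(C)=O)[C@@]3(C)CC[C@@](O)(C(C)C)[C@@H]23)cc1 | target

## Step count and least certain steps

Total: 15 steps. Longest linear sequence: 15 steps (from 1 and 2; 6, 13, 16 and 23 are bought).

**Step 1 (key step, proposed new method).** The most likely failure is loss of enantiofacial control. Acetylene may trap the complexed triplet more slowly than alkenes do, which gives the racemic background reaction and photodecomposition of the catalyst more room. AlBr3 may also start oligomerisation of acetylene, and over-irradiation may send the product into a 1,3-acyl shift.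
Fallback, known chemistry only, setting out from 1 and 2 and returning at 3:
- Uncatalysed irradiation (acetylene-saturated CH2Cl2, −70 °C, Pyrex-filtered lamp) gives the racemic ketone rac-5-methylbicyclo[3.2.0]hept-6-en-2-one F1.
- NaBH4 (MeOH, 0 °C) attacks from the convex face and gives the racemic endo alcohol rac-5-methylbicyclo[3.2.0]hept-6-en-2-ol F2.
- Acylation with Candida antarctica lipase B and vinyl acetate is a kinetic resolution. By the empirical size rule for secondary alcohols the (2R)-alcohol of the wanted series should be acylated, to give (1S,2R,5R)-5-methylbicyclo[3.2.0]hept-6-en-2-yl acetate F3. If the enzyme prefers the other enantiomer, the unreacted alcohol is taken instead.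
- Methanolysis (K2CO3, MeOH) gives (1S,2R,5R)-5-methylbicyclo[3.2.0]hept-6-en-2-ol F4, and Dess–Martin oxidation returns 3.

**Step 8.** The likely failure is addition at the wrong formyl group, with double addition and enolisation-driven epimerisation at C5 as secondary risks; the choice of C10 rests on a steric argument only.
Fallback from 12, returning at 17: the order of the two Grignard reagents is reversed. 16 is added first; if the C6 formyl group is the more reactive one this gives the regioisomeric lactol (3aR,4R,6aS)-6a-methyl-3-(2-methylprop-2-en-1-yl)-4-(propan-2-yl)-4-[(triethylsilyl)oxy]hexahydro-1H-cyclopenta[c]furan-1-ol F5. An excess of 13 then opens it and adds at C10 to give 17.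

**Step 11.** The likely failure is slow or catalyst-independent reduction of the very hindered C6 ketone. Mismatch with the resident stereocentres, conjugate reduction of the vinyl ketone and a reversed size ranking of vinyl against the quaternary carbon are further risks.
Fallback from 18, returning at 21, which uses ring control for C6 instead of catalyst control:
- The same catalyst with one equivalent of catecholborane at −78 °C reduces only the enone, giving the hydroxy ketone 1-[(1S,2S,5R)-2-[(1S)-1-hydroxyprop-2-en-1-yl]-2-methyl-5-(propan-2-yl)-5-[(triethylsilyl)oxy]cyclopentyl]-3-methylbut-3-en-1-one F6.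
- Acetylation gives its acetate F7.
- Ring-closing metathesis gives the ring ketone (3R,3aS,8S,8aS)-6,8a-dimethyl-4-oxo-3-(propan-2-yl)-3-[(triethylsilyl)oxy]-1,2,3,3a,4,5,8,8a-octahydroazulen-8-yl acetate F8.
- LiBH(s-Bu)3 at −78 °C should add from the face of H5, away from the isopropyl-bearing C4, to give 21.

**Step 12.** The likely failure is acetylation at both hydroxyls or at C6.
Fallback from 19, returning at 24, in which the two oxygens are told apart by oxidation state:
- MnO2 oxidises only the allylic C10 carbinol, giving the hydroxy enone 1-[(1S,2R,3R)-2-[(1S)-1-hydroxy-3-methylbut-3-en-1-yl]-1-methyl-3-(propan-2-yl)-3-[(triethylsilyl)oxy]cyclopentyl]prop-2-en-1-one F9.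
- 23 with DMAP gives the C6 4-methoxybenzoate of that enone F10.
- Reduction as in step 11 gives the (10S)-alcohol F11.
- Acetylation gives the diester diene F12.
- Ring-closing metathesis gives the triethylsilyl ether of the target F13, and HF·pyridine gives 24.

**Step 13.** The likely failure is slow loading of the catalyst on the vinyl group beside the quaternary carbon, followed by oligomerisation or alkene migration.
Fallback from 20, returning at 22: the silyl group is removed first (HF·pyridine) to give the less crowded diene (1S)-1-[(1S,2R,3R)-3-hydroxy-2-[(1S)-1-hydroxy-3-methylbut-3-en-1-yl]-1-methyl-3-(propan-2-yl)cyclopentyl]prop-2-en-1-yl acetate F14. Its ring closure gives 22 directly.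

## Further compounds

F1 | step 1 | rac-(1S*,5R*)-5-methylbicyclo[3.2.0]hept-6-en-2-one (racemate, one enantiomer drawn) | C1=C[C@@]2(C)CCC(=O)[C@@H]12
F2 | step 1 | rac-(1S*,2R*,5R*)-5-methylbicyclo[3.2.0]hept-6-en-2-ol (racemate, one enantiomer drawn) | C1=C[C@@]2(C)CC[C@@H](O)[C@@H]12
F3 | step 1 | (1S,2R,5R)-5-methylbicyclo[3.2.0]hept-6-en-2-yl acetate | C1=C[C@@]2(C)CC[C@@H](OC(C)=O)[C@@H]12
F4 | step 1 | (1S,2R,5R)-5-methylbicyclo[3.2.0]hept-6-en-2-ol | C1=C[C@@]2(C)CC[C@@H](O)[C@@H]12
F5 | step 8 | (3aR,4R,6aS)-6a-methyl-3-(2-methylprop-2-en-1-yl)-4-(propan-2-yl)-4-[(triethylsilyl)oxy]hexahydro-1H-cyclopenta[c]furan-1-ol (epimers at C1 and C3) | C=C(C)CC1OC(O)[C@@]2(C)CC[C@@](O[Si](CC)(CC)CC)(C(C)C)[C@@H]12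
F6 | step 11 | 1-[(1S,2S,5R)-2-[(1S)-1-hydroxyprop-2-en-1-yl]-2-methyl-5-(propan-2-yl)-5-[(triethylsilyl)oxy]cyclopentyl]-3-methylbut-3-en-1-one | C=C[C@H](O)[C@@]1(C)CC[C@@](O[Si](CC)(CC)CC)(C(C)C)[C@H]1C(=O)CC(C)=C
F7 | step 11 | (1S)-1-[(1S,2S,3R)-1-methyl-2-(3-methylbut-3-enoyl)-3-(propan-2-yl)-3-[(triethylsilyl)oxy]cyclopentyl]prop-2-en-1-yl acetate | C=C[C@H](OC(C)=O)[C@@]1(C)CC[C@@](O[Si](CC)(CC)CC)(C(C)C)[C@H]1C(=O)CC(C)=C
F8 | step 11 | (3R,3aS,8S,8aS)-6,8a-dimethyl-4-oxo-3-(propan-2-yl)-3-[(triethylsilyl)oxy]-1,2,3,3a,4,5,8,8a-octahydroazulen-8-yl acetate | O=C1CC(C)=C[C@H](OC(C)=O)[C@@]2(C)CC[C@@](O[Si](CC)(CC)CC)(C(C)C)[C@@H]12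
F9 | step 12 | 1-[(1S,2R,3R)-2-[(1S)-1-hydroxy-3-methylbut-3-en-1-yl]-1-methyl-3-(propan-2-yl)-3-[(triethylsilyl)oxy]cyclopentyl]prop-2-en-1-one | C=CC(=O)[C@@]1(C)CC[C@@](O[Si](CC)(CC)CC)(C(C)C)[C@H]1[C@@H](O)CC(C)=C
F10 | step 12 | (1S)-3-methyl-1-[(1R,2S,5R)-2-methyl-2-(prop-2-enoyl)-5-(propan-2-yl)-5-[(triethylsilyl)oxy]cyclopentyl]but-3-en-1-yl 4-methoxybenzoate | COc1ccc(C(=O)O[C@@H](CC(C)=C)[C@@H]2[C@](O[Si](CC)(CC)CC)(C(C)C)CC[C@]2(C)C(=O)C=C)cc1
F11 | step 12 | (1S)-1-[(1R,2S,5R)-2-[(1S)-1-hydroxyprop-2-en-1-yl]-2-methyl-5-(propan-2-yl)-5-[(triethylsilyl)oxy]cyclopentyl]-3-methylbut-3-en-1-yl 4-methoxybenzoate | COc1ccc(C(=O)O[C@@H](CC(C)=C)[C@@H]2[C@](O[Si](CC)(CC)CC)(C(C)C)CC[C@]2(C)[C@@H](O)C=C)cc1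
F12 | step 12 | (1S)-1-[(1R,2S,5R)-2-[(1S)-1-(acetyloxy)prop-2-en-1-yl]-2-methyl-5-(propan-2-yl)-5-[(triethylsilyl)oxy]cyclopentyl]-3-methylbut-3-en-1-yl 4-methoxybenzoate | COc1ccc(C(=O)O[C@@H](CC(C)=C)[C@@H]2[C@](O[Si](CC)(CC)CC)(C(C)C)CC[C@]2(C)[C@@H](OC(C)=O)C=C)cc1
F13 | step 12 | (3R,3aR,4S,8S,8aS)-8-(acetyloxy)-6,8a-dimethyl-3-(propan-2-yl)-3-[(triethylsilyl)oxy]-1,2,3,3a,4,5,8,8a-octahydroazulen-4-yl 4-methoxybenzoate | COc1ccc(C(=O)O[C@H]2CC(C)=C[C@H](OC(C)=O)[C@@]3(C)CC[C@@](O[Si](CC)(CC)CC)(C(C)C)[C@@H]23)cc1
F14 | step 13 | (1S)-1-[(1S,2R,3R)-3-hydroxy-2-[(1S)-1-hydroxy-3-methylbut-3-en-1-yl]-1-methyl-3-(propan-2-yl)cyclopentyl]prop-2-en-1-yl acetate | C=C[C@H](OC(C)=O)[C@@]1(C)CC[C@@](O)(C(C)C)[C@H]1[C@@H](O)CC(C)=C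
A1 | alternative 1 | cis-fused hydroazulene with a C6 1,3-dithiane, free C4 hydroxyl and C10 tert-butyldimethylsilyl ether | S1CCCSC12CC(C)=C[C@H](O[Si](C)(C)C(C)(C)C)[C@@]3(C)CC[C@@](O)(C(C)C)[C@@H]23
A2 | alternative 2 | cis-fused hydroazulen-6-one with C4 triethylsilyl ether and C10 ethylene ketal | O=C1CCCC2(OCCO2)[C@@]3(C)CC[C@@](O[Si](CC)(CC)CC)(C(C)C)[C@@H]13
A3 | alternative 3 | cis-fused hydroazulen-6-one with C3=C4 isopropyl alkene, C8 methyl and C10 tert-butyldimethylsilyl ether | O=C1C[C@@H](C)C[C@H](O[Si](C)(C)C(C)(C)C)[C@@]2(C)CC=C(C(C)C)[C@@H]12
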